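Target numbering: C1 (ring carbon bearing CH2OBz), C2 (OBz), C3 (OAc), C4 and C5 (diol), C6 (=CH). The cyclohexene is cut at C6–C5 and C4–C3: a copper-catalysed asymmetric Diels–Alder reaction of furan-3-ylmethyl benzoate with an acrylimide makes both bonds and gives a 7-oxanorbornene. The step exploits the 1,4-relation of the C3 oxygen and C6 across the ring: the oxygen bridge is the future C3–O, and the bridged allyl ether stores the C6=C1 alkene and the C2 benzoate, released by anti-SN2' opening. The acyl carbon is then excised to a 4,5-alkene, which hydroxyl-directed epoxidation and hydrolysis turn into the trans-diol.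

Key step: step 2

Assumption: the copper catalyst is taken to show the same sense of induction as with unsubstituted furan, so that the (R,R) ligand delivers 4; if the sense proves opposite, the antipodal ligand is used.

Abbreviations: t-Bu-box = 2,2'-(propane-2,2-diyl)bis(4-tert-butyl-4,5-dihydro-1,3-oxazole); cod = cycloocta-1,5-diene; PPF-P(t-Bu)2 = di-tert-butyl{1-[2-(diphenylphosphanyl)ferrocenyl]ethyl}phosphane; dmgH = dimethylglyoximate; acac = acetylacetonate. Atom numbers C1–C6 in the Why lines are the target numbering above.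

Step 1
Reactants: 1 furan-3-ylmethanol
Product: 2 furan-3-ylmethyl benzoate
Conditions: BzCl, Et3N, DMAP (cat.), CH2Cl2, 0 °C to rt
Reagents that add atoms: benzoyl chloride, O=C(Cl)c1ccccc1
Why: DMAP-catalysed O-benzoylation (nucleophilic acyl substitution) of the primary alcohol should be clean because the furan ring is inert to the acyl chloride under buffered basic conditions; no stereocenter is formed.

Step 2
Reactants: 2 furan-3-ylmethyl benzoate; 3 3-acryloyl-1,3-oxazolidin-2-one
Product: 4 3-{[(1R,2R,4R)-5-(benzoyloxymethyl)-7-oxabicyclo[2.2.1]hept-5-en-2-yl]carbonyl}-1,3-oxazolidin-2-one (endo acyl)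
Conditions: [Cu((R,R)-t-Bu-box)](SbF6)2 (cat.), CH2Cl2, −78 °C; cold filtration through silica, then chromatography
Reagents that add atoms: none
Why: The imide 3 chelates the divalent copper centre through both carbonyl groups in a square-planar array and the furan adds to the exposed face of the s-cis acrylimide in a concerted, asynchronous Diels–Alder reaction; the closest known reaction type is the copper bis(oxazoline)-catalysed cycloaddition of furan itself with this acrylimide. The six-membered carbocycle is closed by a suprafacial [4+2] cycloaddition that forms C6–C5 and C4–C3 in one event, the furan oxygen being carried along as the bridge of the 7-oxabicyclo[2.2.1]heptene. The bridgehead that becomes C3 (and its partner C6) is set by which furan face adds, and that face is fixed jointly by the ligand-controlled face of the dienophile, the endo orientation of the acyl group and the regiochemistry; the acyl-bearing C4 centre is also set by the catalyst but is sacrificial. The step needs regioselectivity (acyl-bearing carbon bonded to the unsubstituted furan C5), endo selectivity and facial selectivity: the first should come from the larger HOMO coefficient at C2 of the 3-alkyl-substituted furan together with the endo acyl group avoiding the substituted C3, the second from kinetic control at low temperature, the third from the tert-butyl groups of the ligand. Regioisomers and exo isomers are constitutional isomers or diastereomers of 4, so their removal by chromatography should not erode its enantiomeric purity. The cycloaddition is reversible, so the catalyst is removed before the mixture is warmed.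

Step 3
Reactants: 4 3-{[(1R,2R,4R)-5-(benzoyloxymethyl)-7-oxabicyclo[2.2.1]hept-5-en-2-yl]carbonyl}-1,3-oxazolidin-2-one
Product: 5 (1S,5R,6S)-2-(benzoyloxymethyl)-6-hydroxy-5-(2-oxo-1,3-oxazolidine-3-carbonyl)cyclohex-2-en-1-yl benzoate
Conditions: [Rh(cod)Cl]2 (cat.), PPF-P(t-Bu)2 (cat., the matched enantiomer for opening 4), PhCO2H, Et3N, THF, 60 °C
Reagents that add atoms: benzoic acid, O=C(O)c1ccccc1
Why: In this rhodium-catalysed anti-SN2' ring opening of an oxabicyclic alkene with a carboxylate, monovalent rhodium should insert from the exo face into the strained allylic C–O bond next to the substituted alkene carbon, and benzoate should attack the unsubstituted terminus of the resulting π-allyl from the face opposite the metal, so that the new C2 benzoate is trans to the C3 hydroxyl left by the bridge and the alkene moves to C6=C1.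

Step 4
Reactants: 5 (1S,5R,6S)-2-(benzoyloxymethyl)-6-hydroxy-5-(2-oxo-1,3-oxazolidine-3-carbonyl)cyclohex-2-en-1-yl benzoate
Product: 7 (1R,5S,6S)-5-(benzoyloxy)-4-(benzoyloxymethyl)-6-hydroxycyclohex-3-ene-1-carboxylic acid, via peroxy acid 6 (not isolated)
Conditions: LiOH, H2O2, THF–H2O, 0 °C; then Na2SO3; then aq. HCl to pH 3
Reagents that add atoms: hydrogen peroxide, OO
Why: Hydroperoxide-mediated cleavage of the N-acyl oxazolidinone (attack of LiOOH on the exocyclic imide carbonyl, then sulfite reduction of the peroxy acid) should free the acid faster than the benzoates are attacked; no stereocenter is formed and the C4 centre is sacrificial.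

Step 5
Reactants: 7 (1R,5S,6S)-5-(benzoyloxy)-4-(benzoyloxymethyl)-6-hydroxycyclohex-3-ene-1-carboxylic acid
Product: 8 (1S,6S)-2-(benzoyloxymethyl)-6-hydroxycyclohexa-2,4-dien-1-yl benzoate
Conditions: 9-mesityl-10-phenylacridinium BF4 (cat.), Co(dmgH)2(py)Cl (cat.), K3PO4 (cat.), MeOH–H2O, blue LED, rt
Reagents that add atoms: none
Why: In this photocatalytic dehydrogenative decarboxyolefination the excited acridinium oxidises the carboxylate, loss of CO2 gives the C4 radical, and the cobaloxime should abstract the weak allylic hydrogen at C5 so that the conjugated 4,5-alkene forms in preference to the enol toward C3; the C4 stereocenter is destroyed and C2 and C3 are untouched.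

Step 6
Reactants: 8 (1S,6S)-2-(benzoyloxymethyl)-6-hydroxycyclohexa-2,4-dien-1-yl benzoate
Product: 9 (1R,2R,3S,6S)-4-(benzoyloxymethyl)-2-hydroxy-7-oxabicyclo[4.1.0]hept-4-en-3-yl benzoate (epoxide cis to the hydroxyl)
Conditions: VO(acac)2 (cat.), t-BuOOH, CH2Cl2, 0 °C
Reagents that add atoms: tert-butyl hydroperoxide, CC(C)(C)OO
Why: In this hydroxyl-directed vanadium-catalysed epoxidation the C3 hydroxyl binds the oxovanadium alkylperoxide and should deliver oxygen to the adjacent C4=C5 alkene on its own face, setting both epoxide carbons cis to C3–OH, while the more remote, ester-deactivated C6=C1 alkene is left alone.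

Step 7
Reactants: 9 (1R,2R,3S,6S)-4-(benzoyloxymethyl)-2-hydroxy-7-oxabicyclo[4.1.0]hept-4-en-3-yl benzoate
Product: 10 (1S,2R,3S,6S)-2-acetoxy-4-(benzoyloxymethyl)-7-oxabicyclo[4.1.0]hept-4-en-3-yl benzoate
Conditions: Ac2O, pyridine, DMAP (cat.), CH2Cl2, 0 °C
Reagents that add atoms: acetic anhydride, CC(=O)OC(C)=O
Why: DMAP-catalysed acetylation of the only free hydroxyl should install the C3 acetate without touching the vinyl epoxide; no stereocenter is formed.

Step 8
Reactants: 10 (1S,2R,3S,6S)-2-acetoxy-4-(benzoyloxymethyl)-7-oxabicyclo[4.1.0]hept-4-en-3-yl benzoate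
Product: 11 [(3R,4S,5S,6S)-5-acetoxy-6-(benzoyloxy)-3,4-dihydroxycyclohex-1-en-1-yl]methyl benzoate
Conditions: H2O, HClO4 (cat.), THF, 0 °C
Reagents that add atoms: water, O
Why: In this acid-catalysed hydrolysis of a vinyl epoxide water should attack the allylic C5 anti to the epoxide oxygen, inverting C5 and leaving that oxygen on C4 with retention, which gives the 4,5-trans-diol with C4–OH cis to the C3 acetate; the cis acetate cannot reach the rear face of C4, so it should not participate.

Compound list
1 | furan-3-ylmethanol | OCc1ccoc1 | starting material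
2 | furan-3-ylmethyl benzoate | O=C(OCc1ccoc1)c1ccccc1 | intermediate
3 | 3-acryloyl-1,3-oxazolidin-2-one | C=CC(=O)N1CCOC1=O | starting material
4 | 3-{[(1R,2R,4R)-5-(benzoyloxymethyl)-7-oxabicyclo[2.2.1]hept-5-en-2-yl]carbonyl}-1,3-oxazolidin-2-one (endo acyl) | O=C(OCC1=C[C@H]2O[C@@H]1C[C@H]2C(=O)N1CCOC1=O)c1ccccc1 | intermediate
5 | (1S,5R,6S)-2-(benzoyloxymethyl)-6-hydroxy-5-(2-oxo-1,3-oxazolidine-3-carbonyl)cyclohex-2-en-1-yl benzoate | O[C@H]1[C@H](C(=O)N2CCOC2=O)CC=C(COC(=O)c2ccccc2)[C@@H]1OC(=O)c1ccccc1 | intermediate
6 | (1R,5S,6S)-5-(benzoyloxy)-4-(benzoyloxymethyl)-6-hydroxycyclohex-3-ene-1-carboperoxoic acid (not isolated) | O[C@H]1[C@H](C(=O)OO)CC=C(COC(=O)c2ccccc2)[C@@H]1OC(=O)c1ccccc1 | intermediate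
7 | (1R,5S,6S)-5-(benzoyloxy)-4-(benzoyloxymethyl)-6-hydroxycyclohex-3-ene-1-carboxylic acid | O[C@H]1[C@H](C(O)=O)CC=C(COC(=O)c2ccccc2)[C@@H]1OC(=O)c1ccccc1 | intermediate
8 | (1S,6S)-2-(benzoyloxymethyl)-6-hydroxycyclohexa-2,4-dien-1-yl benzoate | O[C@H]1C=CC=C(COC(=O)c2ccccc2)[C@@H]1OC(=O)c1ccccc1 | intermediate
9 | (1R,2R,3S,6S)-4-(benzoyloxymethyl)-2-hydroxy-7-oxabicyclo[4.1.0]hept-4-en-3-yl benzoate | O[C@H]1[C@H]2O[C@H]2C=C(COC(=O)c2ccccc2)[C@@H]1OC(=O)c1ccccc1 | intermediate
10 | (1S,2R,3S,6S)-2-acetoxy-4-(benzoyloxymethyl)-7-oxabicyclo[4.1.0]hept-4-en-3-yl benzoate | CC(=O)O[C@H]1[C@H]2O[C@H]2C=C(COC(=O)c2ccccc2)[C@@H]1OC(=O)c1ccccc1 | intermediate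
11 | [(3R,4S,5S,6S)-5-acetoxy-6-(benzoyloxy)-3,4-dihydroxycyclohex-1-en-1-yl]methyl benzoate | CC(=O)O[C@H]1[C@@H](O)[C@H](O)C=C(COC(=O)c2ccccc2)[C@@H]1OC(=O)c1ccccc1 | target

Total step count: 8. Longest linear sequence: 8 steps (1 to 11).

Steps most likely to fail

Step 3. The rhodium catalyst may fail to engage the trisubstituted alkene, or may ionise the allylic benzoate instead of the bridge. The endo imide carbonyl may capture the allyl intermediate intramolecularly, and 4 may undergo cycloreversion at the reaction temperature. The fallback sets out from 4 and returns at 5 without a transition metal. A Lewis-acid-assisted bromide opening in the anti-SN2' sense (MgBr2·OEt2, CH2Cl2, −40 °C) should give the trans-bromohydrin 3-{[(1R,5S,6S)-5-bromo-4-(benzoyloxymethyl)-6-hydroxycyclohex-3-en-1-yl]carbonyl}-1,3-oxazolidin-2-one F1. DBU in CH2Cl2 should then close it, with inversion at the allylic carbon, to the vinyl epoxide 3-{[(1S,2R,6R)-5-(benzoyloxymethyl)-7-oxabicyclo[4.1.0]hept-4-en-2-yl]carbonyl}-1,3-oxazolidin-2-one F2. Benzoic acid (toluene, 50 °C) should open F2 at the allylic C2 with a second inversion, which gives 5 with the same trans relationship.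

Step 2. Regio- and endo-selectivity may erode with the weakly directing CH2OBz group, facial discrimination may be poorer than with furan itself, the furan may add in a conjugate (Friedel–Crafts-type) manner, and the adduct may revert on warming. The fallback sets out from 2 and returns at 4 by classical resolution instead of catalysis. A thermal Diels–Alder reaction of 2 with acrylic acid (neat, rt) should give, after crystallisation, the racemic endo acid 5-(benzoyloxymethyl)-7-oxabicyclo[2.2.1]hept-5-ene-2-carboxylic acid F3. Salt formation with 1-phenylethylamine (the enantiomer that gives the less soluble salt with the required acid) and recrystallisation should give the 1-phenylethylammonium (1R,2R,4R)-carboxylate F4, and dilute HCl frees the (1R,2R,4R)-5-(benzoyloxymethyl)-7-oxabicyclo[2.2.1]hept-5-ene-2-carboxylic acid F5. Pivaloyl chloride and Et3N convert F5 in the flask into the mixed pivalic anhydride F6, which acylates 1,3-oxazolidin-2-one (LiCl, THF) to give 4.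

Step 5. Hydrogen abstraction may occur toward C3 and give an enol and then a ketone, and the dienol may isomerise or aromatise by loss of benzoic acid under irradiation. The fallback sets out from 7 and returns at 8 by a Barton decarboxylation and selenoxide elimination. DCC and N-hydroxypyridine-2-thione should give the 2-thioxopyridin-1(2H)-yl ester F7 of 7. Irradiation with PhSeSePh should give the selenide (1S,6R)-2-(benzoyloxymethyl)-6-hydroxy-5-(phenylselanyl)cyclohex-2-en-1-yl benzoate F8 as a mixture of C5 epimers. H2O2 (THF, 0 °C) should oxidise it to the selenoxide F9, whose syn-elimination, directed away from the carbinol carbon, should give 8.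

Further compounds
F1 | step 3 | 3-{[(1R,5S,6S)-5-bromo-4-(benzoyloxymethyl)-6-hydroxycyclohex-3-en-1-yl]carbonyl}-1,3-oxazolidin-2-one | O[C@H]1[C@H](C(=O)N2CCOC2=O)CC=C(COC(=O)c2ccccc2)[C@@H]1Br
F2 | step 3 | 3-{[(1S,2R,6R)-5-(benzoyloxymethyl)-7-oxabicyclo[4.1.0]hept-4-en-2-yl]carbonyl}-1,3-oxazolidin-2-one | O=C1OCCN1C(=O)[C@@H]1CC=C(COC(=O)c2ccccc2)[C@H]2O[C@@H]12
F3 | step 2 | racemic endo 5-(benzoyloxymethyl)-7-oxabicyclo[2.2.1]hept-5-ene-2-carboxylic acid (relative configuration shown) | O=C(OCC1=C[C@H]2O[C@@H]1C[C@H]2C(O)=O)c1ccccc1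
F4 | step 2 | 1-phenylethylammonium (1R,2R,4R)-5-(benzoyloxymethyl)-7-oxabicyclo[2.2.1]hept-5-ene-2-carboxylate (the structure does not show the hand of the amine) | O=C(OCC1=C[C@H]2O[C@@H]1C[C@H]2C([O-])=O)c1ccccc1.CC([NH3+])c1ccccc1
F5 | step 2 | (1R,2R,4R)-5-(benzoyloxymethyl)-7-oxabicyclo[2.2.1]hept-5-ene-2-carboxylic acid (single enantiomer) | O=C(OCC1=C[C@H]2O[C@@H]1C[C@H]2C(O)=O)c1ccccc1
F6 | step 2 | (1R,2R,4R)-5-(benzoyloxymethyl)-7-oxabicyclo[2.2.1]hept-5-ene-2-carboxylic pivalic anhydride | O=C(OCC1=C[C@H]2O[C@@H]1C[C@H]2C(=O)OC(=O)C(C)(C)C)c1ccccc1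
F7 | step 5 | 2-thioxopyridin-1(2H)-yl (1R,5S,6S)-5-(benzoyloxy)-4-(benzoyloxymethyl)-6-hydroxycyclohex-3-ene-1-carboxylate | O[C@H]1[C@H](C(=O)ON2C=CC=CC2=S)CC=C(COC(=O)c2ccccc2)[C@@H]1OC(=O)c1ccccc1
F8 | step 5 | (1S,6R)-2-(benzoyloxymethyl)-6-hydroxy-5-(phenylselanyl)cyclohex-2-en-1-yl benzoate (C5 epimers) | O[C@H]1C([Se]c2ccccc2)CC=C(COC(=O)c2ccccc2)[C@@H]1OC(=O)c1ccccc1
F9 | step 5 | (1S,6R)-2-(benzoyloxymethyl)-6-hydroxy-5-(phenylseleninyl)cyclohex-2-en-1-yl benzoate (C5 epimers) | O[C@H]1C([Se](=O)c2ccccc2)CC=C(COC(=O)c2ccccc2)[C@@H]1OC(=O)c1ccccc1
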